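(The numbers are made up; what happens was integrated by code.)

Wednesday's flask, whose charge of G is the lowest of the series, is the neighbour from which the charge of G for the next run is chosen, with Q as the product wanted.

    G + D ⇌ G.D (K1 = 32 M⁻¹, k1 = 0.21 M⁻¹ h⁻¹)
    G.D ⇌ Q + Z (K2 = 0.011 M, k2 = 0.024 h⁻¹)
    G + Q → G.Q (k3 = 0.63 M⁻¹ h⁻¹)

| setting | Wednesday's | Monday's | Tuesday's | Sunday's | Saturday's |
|---|---|---|---|---|---|
| G | 0.012 M | 0.025 M | 0.050 M | 0.10 M | 0.20 M |
| D | 0.0500 M | 0.0500 M | 0.0500 M | 0.0500 M | 0.0500 M |
| time | 2.0 d | 2.0 d | 2.0 d | 2.0 d | 2.0 d |

- percentages count the G that a species holds: one G.Q counts as two
- "hardly changes" means that all values lie within two and a half points (for a concentration: within two and a half percent of the largest)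
- run time (Wednesday's): 2.0 d

- [Q] at the end for Wednesday's, Monday's, Tuesday's, Sunday's, Saturday's, in this order
- how that number moves from the first to the last of them (rises, then falls / falls, then rises / falls all the way / hardly changes / rises all the way)

The choice can be reckoned by counting turnovers. Q forms through G.D and is taken away by G in step 3. Wednesday's gives 0.363 for the turnover count of Q, the number of lifetimes of Q against G that fit into the run, taken as the rate constant of step 3 times the charge of G times the run time. If Q is supplied evenly and G is held at its charge, the share of Q that survives is one minus exp(−N), divided by N, where N is that count.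

The supply comes from a chain of two steps with the back steps left aside. In this reckoning the larger charge is held fixed, which makes step 1 pseudo-first-order, and the smaller charge is taken as the limiting reagent; Tuesday's, whose two charges are level, is reckoned like Wednesday's and Monday's. For these three flasks the reckoned fraction of the charge of G passed through to Q is 0.172. The reckoned fraction of the charge of D is 0.292 for Sunday's and 0.440 for Saturday's.

Supply times surviving share then gives, in the order asked, 0.00173 M, 0.00301 M, 0.00443 M, 0.00460 M and 0.00363 M. From Sunday's to Saturday's the count doubles, while the supply grows by a factor of 1.51. The reckoning therefore commits the next run to Sunday's charge.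

The forecast gave 0.0015 M, 0.0026 M, 0.0038 M, 0.0044 M and 0.0037 M, a row that rises, then falls, and added that “the last two values are close enough that the peak is not certain”. Its value for Wednesday's is lower than the reckoned one, but its highest value also stands at Sunday's.

The simulation gives 0.00161 M, 0.00282 M, 0.00414 M, 0.00478 M and 0.00389 M: the row rises, then falls, with the turn read at 0.097 M of G and 0.00478 M of Q. At the end of Wednesday's, with a count of 0.363, Q is made 6.40 times faster than it is used up, each step taken net. Saturday's count of 6.05 gives a reckoned surviving share of 16.5 %, with G held at its charge. At the end of Saturday's, Q holds 1.95 % and G.Q holds 13.4 % of the G charged, so 22.5 % of the Q formed stands free.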